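The plan reads the O–C(=O) unit of the γ-lactone ring (O, C12, C11, C7, C6; germacrane numbering) as carbon dioxide. C6 is allylic to C4=C5 and 1,4-related to the oxygen on C3. This is the pattern left by a vinyl epoxide opened at its far end. In one flask the 2-bromoalkene of an open-chain precursor is lithiated at C11 and takes up CO2 (C11–C12). The carboxylate then closes on C6 (O–C6) of the π-allyl complex that zerovalent palladium makes from the C3–C4 epoxide. This sets C6 and the E-alkene C4=C5 and frees the hydroxyl on C3. The precursor is an acyclic epoxy tetraene brominated at C11. Metathesis closes the ten-membered ring last.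

Key step: step 10

Remark: germacrane numbering is used for all intermediates. C1–C10 are the later ring carbons, C11 is the lactone α-carbon, C12 the lactone C=O, C13 the methyl on C11, C14 the methyl on C10 and C15 the methyl on C4. C2′ is the stereocentre of the acyl side chain. Compounds 1, 2, 6, 9, 12, 15, 20 and 24 are taken as purchasable.

Step 1
Reactants: 1 prop-2-yn-1-ol; 2 allyl bromide
Product: 4 (2E)-2-methylhexa-2,5-dien-1-ol, via alkenylalane 3 (not isolated)
Conditions: AlMe3 (3 equiv), Cp2ZrCl2 (0.25 equiv), CH2Cl2, 0 °C to rt; then 2, Pd(PPh3)4 (3 mol%), THF, rt; aqueous work-up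
Reagents that add atoms: trimethylaluminium, C[Al](C)C; allyl bromide 2, C=CCBr
Why: Negishi zirconium-catalysed carboalumination adds methyl and aluminium syn across the alkyne with methyl on the inner carbon, and the palladium-catalysed allylation of alkenylalane 3 proceeds with retention, so the E-trisubstituted alkene (later C3=C4 with C15) and the terminal alkene needed for metathesis are set in one flask.

Step 2
Reactants: 4 (2E)-2-methylhexa-2,5-dien-1-ol
Product: 5 (2E)-2-methylhexa-2,5-dienal
Conditions: MnO2 (15 equiv), CH2Cl2, rt
Reagents that add atoms: none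
Why: Allylic oxidation with MnO2 is neutral and selective for the allylic alcohol, so the skipped diene is not drawn into conjugation and the E geometry is kept.

Step 3
Reactants: 5 (2E)-2-methylhexa-2,5-dienal; 6 (E)-1,2-bis(tributylstannyl)ethene
Product: 8 rac-(1E,4E)-4-methyl-1-(tributylstannyl)octa-1,4,7-trien-3-ol, via stannylvinyllithium 7 (not isolated)
Conditions: 6, n-BuLi (1.0 equiv), THF, −78 °C; then 5, −78 °C; H2O
Reagents that add atoms: (E)-1,2-bis(tributylstannyl)ethene 6, CCCC[Sn](CCCC)(CCCC)/C=C/[Sn](CCCC)(CCCC)CCCC
Why: Tin–lithium exchange of one stannyl group gives the configurationally stable E-vinyllithium 7, which adds 1,2 to the enal at low temperature and creates C5 as a racemate that step 5 resolves.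

Step 4
Reactants: 8 rac-(1E,4E)-4-methyl-1-(tributylstannyl)octa-1,4,7-trien-3-ol; 9 1,1-dibromoethene
Product: 10 rac-(3E,6E)-2-bromo-6-methyldeca-1,3,6,9-tetraen-5-ol
Conditions: 9 (5 equiv), Pd2(dba)3 (2.5 mol%), AsPh3 (10 mol%), NMP, rt
Reagents that add atoms: 1,1-dibromoethene 9, C=C(Br)Br
Why: Stille coupling proceeds with retention at the E-alkenylstannane, and because the geminal dibromide undergoes oxidative addition faster than the 2-bromodiene product, an excess of 9 stops the reaction after one coupling and leaves the bromine on C11.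

Step 5
Reactants: 10 rac-(3E,6E)-2-bromo-6-methyldeca-1,3,6,9-tetraen-5-ol
Product: 11 (1S,2E)-4-bromo-1-[(2S,3S)-2-methyl-3-(prop-2-enyl)oxiran-2-yl]penta-2,4-dien-1-ol
Conditions: Ti(Oi-Pr)4 (0.15 equiv), L-(+)-diisopropyl tartrate (0.2 equiv), t-BuOOH (0.55 equiv), 4 Å MS, CH2Cl2, −20 °C, stopped near half conversion
Reagents that add atoms: tert-butyl hydroperoxide, CC(C)(C)OO
Why: In this Sharpless kinetic resolution with L-(+)-tartrate the S enantiomer of 10 is epoxidised fast and only at the electron-rich trisubstituted C3=C4 alkene, from the face fixed by the tartrate, to the erythro epoxy alcohol with C3, C4 and C5 all S, while the R enantiomer reacts slowly at this alkene and is removed by chromatography.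

Step 6
Reactants: 11 epoxy alcohol; 12 N,N-dimethylacetamide dimethyl acetal
Product: 14 (3R,4E)-3-(1-bromoethenyl)-N,N-dimethyl-5-[(2S,3S)-2-methyl-3-(prop-2-enyl)oxiran-2-yl]pent-4-enamide, via ketene N,O-acetal 13 (not isolated)
Conditions: 12 (4 equiv), toluene, 110 °C, removal of MeOH
Reagents that add atoms: N,N-dimethylacetamide dimethyl acetal 12, CC(OC)(OC)N(C)C
Why: In this neutral Eschenmoser–Claisen rearrangement the ketene N,O-acetal 13 reacts through a chair with the oxiranyl group equatorial, so the chirality of C5 passes suprafacially to C7, the new C5=C6 alkene is E, and the epoxide, which masks the second allylic alkene, ends up as a vinyl epoxide.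

Step 7
Reactants: 14 amide; 15 2-bromopropene
Product: 17 (5R,6E)-5-(1-bromoethenyl)-2-methyl-7-[(2S,3S)-2-methyl-3-(prop-2-enyl)oxiran-2-yl]hepta-1,6-dien-3-one, via isopropenyllithium 16 (not isolated)
Conditions: 15, t-BuLi (2 equiv), Et2O, −78 °C; then 14, THF, −78 °C; AcOH quench at −78 °C
Reagents that add atoms: 2-bromopropene 15, C=C(C)Br
Why: Addition of an organolithium to a tertiary amide stops at the lithium hemiaminal, which gives the enone only on the acidic quench, and at −78 °C this addition is faster than bromine–lithium exchange between two alkenyl partners or opening of the hindered epoxide.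

Step 8
Reactants: 17 enone
Product: 18 (3S,5R,6E)-5-(1-bromoethenyl)-2-methyl-7-[(2S,3S)-2-methyl-3-(prop-2-enyl)oxiran-2-yl]hepta-1,6-dien-3-ol
Conditions: (R)-2-methyl-CBS-oxazaborolidine (0.2 equiv), catecholborane (1.5 equiv), toluene, −78 °C
Reagents that add atoms: none
Why: In the Corey–Bakshi–Shibata reduction the α-branched alkenyl group acts as the large substituent, so the R catalyst gives the S alcohol at C9 under reagent control, and catecholborane at −78 °C leaves alkenes and epoxide untouched.

Step 9
Reactants: 18 allylic alcohol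
Product: 19 tert-butyldimethylsilyl ether of 18
Conditions: TBSCl, imidazole, DMF, rt
Reagents that add atoms: tert-butyldimethylsilyl chloride, CC(C)(C)[Si](C)(C)Cl
Why: Standard silylation masks the C9 hydroxyl, so that it cannot compete as a nucleophile for the π-allyl complex in step 10 and the C3 hydroxyl can later be acylated alone.

Step 10
Reactants: 19 silyl ether; 20 carbon dioxide
Product: 23 (4S,5R)-4-[(2S)-2-(tert-butyldimethylsilyloxy)-3-methylbut-3-enyl]-5-[(1E,3S)-3-hydroxy-2-methylhexa-1,5-dienyl]-3-methylideneoxolan-2-one, via alkenyllithium 21 (not isolated), via lithium carboxylate 22 (not isolated)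
Conditions: t-BuLi (2.05 equiv), THF, −78 °C, 10 min; dry CO2, −78 to 0 °C; argon purge; Pd(PPh3)4 (5 mol%), rt; AcOH (1 equiv)
Reagents that add atoms: carbon dioxide 20, O=C=O
Why: Bromine–lithium exchange at C11 outruns attack on the hindered trisubstituted epoxide at −78 °C, alkenyllithium 21 adds to CO2 to form C11–C12, and after the excess gas is purged zerovalent palladium ionises the C4–O bond of the vinyl epoxide with inversion to a syn,syn π-allyl complex spanning C4–C6, whose C6 terminus is attacked by the tethered carboxylate of 22 anti to the metal to form O–C6. The closest known reaction types are the carboxylation of an alkenyllithium and the Tsuji–Trost 1,4-opening of vinyl epoxides by carboxylic acids, run here one after the other in one flask. The lactone ring closes in a 5-exo mode on the allyl terminus, whereas attack at C4 would need a seven-membered ring and a fully substituted carbon, which secures the regioselectivity. C6 is the only new stereocentre and is fixed by double inversion, that is by 1,4-transfer of chirality from C4 of the epoxide, and this sense is matched with C7 because it gives the trans-disubstituted lactone. The E geometry of C4=C5 follows from the W-shaped allyl unit with C3 and C7 both syn, and C3 keeps its oxygen and its configuration. The step needs palladium to act on the vinyl epoxide alone, which holds because no other allylic leaving group is present and no carbon–bromine bond is left after the lithiation.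

Step 11
Reactants: 23 hydroxy α-methylene lactone; 24 (R)-2-methylbutanoic acid
Product: 25 C3 (R)-2-methylbutanoate of 23
Conditions: 24 (1.5 equiv), DCC, DMAP (0.2 equiv), CH2Cl2, 0 °C to rt
Reagents that add atoms: (R)-2-methylbutanoic acid 24, CC[C@@H](C)C(=O)O
Why: Steglich esterification acylates the only free hydroxyl (C3) with retention at C3 and, under these mild conditions, without racemisation at C2′ of the acid.

Step 12
Reactants: 25 α-methylene lactone ester
Product: 27 (3R,4S,5S)-α-methyl lactone (C11 R; otherwise as 25), via lithium enolate 26 (not isolated)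
Conditions: LiBH(s-Bu)3 (1.05 equiv), THF, −78 °C; then 2,6-di-tert-butyl-4-methylphenol, −78 °C
Reagents that add atoms: none
Why: Conjugate hydride addition to the α-methylene lactone gives lithium enolate 26, and kinetic protonation by the bulky phenol from the face opposite to the C8 side chain on C7 places the C13 methyl cis to that chain, which is the R configuration at C11.

Step 13
Reactants: 27 α-methyl lactone silyl ether
Product: 28 seco-alcohol (27 without the silyl group)
Conditions: HF·pyridine, pyridine, THF, 0 °C to rt
Reagents that add atoms: none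
Why: Fluoride-mediated cleavage of the silyl ether under buffered, non-basic conditions frees the C9 hydroxyl without epimerising the kinetically set C11 or touching the esters.

Step 14
Reactants: 28 seco-alcohol
Product: 29 CNP0276536.1 (target)
Conditions: second-generation Hoveyda–Grubbs catalyst (10 mol%), 1,4-benzoquinone (20 mol%), toluene (1 mM), 80 °C
Reagents that add atoms: none
Why: Ring-closing metathesis starts at the terminal alkene and closes on the 1,1-disubstituted alkene with loss of ethene, and the strain of a ten-membered ring that already holds the E-alkene C4=C5 and the trans-fused lactone favours the Z geometry at C1=C10.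

Compound list
1 | prop-2-yn-1-ol | C#CCO | starting material
2 | allyl bromide | C=CCBr | starting material
3 | (E)-alkenylalane from carboalumination of 1 | C[Al](C)OC/C(C)=C/[Al](C)C | intermediate
4 | (2E)-2-methylhexa-2,5-dien-1-ol | OC/C(C)=C/CC=C | intermediate
5 | (2E)-2-methylhexa-2,5-dienal | O=C/C(C)=C/CC=C | intermediate
6 | (E)-1,2-bis(tributylstannyl)ethene | CCCC[Sn](CCCC)(CCCC)/C=C/[Sn](CCCC)(CCCC)CCCC | starting material
7 | (E)-2-(tributylstannyl)vinyllithium | [Li]/C=C/[Sn](CCCC)(CCCC)CCCC | intermediate
8 | rac-(1E,4E)-4-methyl-1-(tributylstannyl)octa-1,4,7-trien-3-ol | CCCC[Sn](CCCC)(CCCC)/C=C/C(O)/C(C)=C/CC=C | intermediate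
9 | 1,1-dibromoethene | C=C(Br)Br | starting material
10 | rac-(3E,6E)-2-bromo-6-methyldeca-1,3,6,9-tetraen-5-ol | C=C(Br)/C=C/C(O)/C(C)=C/CC=C | intermediate
11 | epoxy alcohol (C3 S, C4 S, C5 S) | C=C(Br)/C=C/[C@H](O)[C@]1(C)O[C@H]1CC=C | intermediate
12 | N,N-dimethylacetamide dimethyl acetal | CC(OC)(OC)N(C)C | starting material
13 | ketene N,O-acetal of 11 | C=C(Br)/C=C/[C@H](OC(=C)N(C)C)[C@]1(C)O[C@H]1CC=C | intermediate
14 | vinyl epoxide amide (C3 S, C4 S, C7 R, 5E) | CN(C)C(=O)C[C@@H](C(Br)=C)/C=C/[C@]1(C)O[C@H]1CC=C | intermediate
15 | 2-bromopropene | C=C(C)Br | starting material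
16 | isopropenyllithium | [Li]C(C)=C | intermediate
17 | isopropenyl ketone (C9 ketone) | C=C(C)C(=O)C[C@@H](C(Br)=C)/C=C/[C@]1(C)O[C@H]1CC=C | intermediate
18 | allylic alcohol (C9 S) | C=C(C)[C@@H](O)C[C@@H](C(Br)=C)/C=C/[C@]1(C)O[C@H]1CC=C | intermediate
19 | C9 tert-butyldimethylsilyl ether | C=C(C)[C@@H](O[Si](C)(C)C(C)(C)C)C[C@@H](C(Br)=C)/C=C/[C@]1(C)O[C@H]1CC=C | intermediate
20 | carbon dioxide | O=C=O | starting material
21 | C11 alkenyllithium | C=C(C)[C@@H](O[Si](C)(C)C(C)(C)C)C[C@@H](C([Li])=C)/C=C/[C@]1(C)O[C@H]1CC=C | intermediate
22 | lithium 2-substituted acrylate | C=C(C)[C@@H](O[Si](C)(C)C(C)(C)C)C[C@@H](C(=C)C(=O)[O-])/C=C/[C@]1(C)O[C@H]1CC=C.[Li+] | intermediate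
23 | hydroxy α-methylene trans-lactone (C3 S, C6 R, C7 S, C9 S, 4E) | C=C(C)[C@@H](O[Si](C)(C)C(C)(C)C)C[C@@H]1[C@@H](/C=C(\C)[C@@H](O)CC=C)OC(=O)C1=C | intermediate
24 | (R)-2-methylbutanoic acid | CC[C@@H](C)C(=O)O | starting material
25 | C3 (R)-2-methylbutanoate of 23 | C=C(C)[C@@H](O[Si](C)(C)C(C)(C)C)C[C@@H]1[C@@H](/C=C(\C)[C@@H](OC(=O)[C@H](C)CC)CC=C)OC(=O)C1=C | intermediate
26 | lithium lactone enolate | C=C(C)[C@@H](O[Si](C)(C)C(C)(C)C)C[C@@H]1[C@@H](/C=C(\C)[C@@H](OC(=O)[C@H](C)CC)CC=C)OC([O-])=C1C.[Li+] | intermediate
27 | α-methyl lactone (C11 R, C6 S, C7 S) | C=C(C)[C@@H](O[Si](C)(C)C(C)(C)C)C[C@@H]1[C@@H](/C=C(\C)[C@@H](OC(=O)[C@H](C)CC)CC=C)OC(=O)[C@@H]1C | intermediate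
28 | seco-alcohol | C=C(C)[C@@H](O)C[C@@H]1[C@@H](/C=C(\C)[C@@H](OC(=O)[C@H](C)CC)CC=C)OC(=O)[C@@H]1C | intermediate
29 | CNP0276536.1 | CC[C@@H](C)C(=O)O[C@H]1C/C=C(/C)[C@@H](O)C[C@@H]2[C@@H](/C=C/1C)OC(=O)[C@@H]2C | target

Total step count: 14. Longest linear sequence: 14 steps (from 1).

Steps most likely to fail

1. Step 14 (ring closure). The ruthenium alkylidene formed at the terminal alkene may couple with a second molecule faster than it engages the hindered 1,1-disubstituted alkene next to the free hydroxyl. Ruthenium hydrides may also isomerise the allylic alcohol. Fallback: set out from 28 and oxidise the C9 hydroxyl with Dess–Martin periodinane to the seco-enone F1. Close the ring by metathesis at the ketone level to the macrocyclic Z-enone F2. Set C9 last by Corey–Bakshi–Shibata reduction with the R oxazaborolidine and catecholborane. This comes back to the route at 29.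

2. Step 10 (key step). The alkenyllithium may be quenched by proton transfer from the doubly allylic C7–H or may attack the epoxide before CO2 arrives. The π-allyl complex may lose its stereochemical fidelity through exchange of palladium between the two allyl faces. The lithium alkoxide formed at C3 may add to the α-methylene lactone. Fallback: set out from 19 and build the lactone from the other side.
   - Open the vinyl epoxide with acetic acid under Pd(PPh3)4 catalysis (the same double inversion) to the 6-acetoxy-3-ol F3.
   - Cleave the acetate with K2CO3 in methanol to the 3,6-diol F4.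
   - Close the α-methylene lactone by palladium-catalysed carbonylation of the alkenyl bromide (Pd(PPh3)4, CO 1 atm, Et3N, MeCN, 60 °C). Only the C6 hydroxyl can form a five-membered ring here.
   - This comes back to the route at 23.

3. Step 12 (C11). Protonation of the flexible monocyclic enolate may show poor facial selectivity, or the kinetic cis product may equilibrate to the more stable trans α-methyl lactone.

Further compounds
F1 | step 14 | seco-enone (C9 ketone of 28) | C=C(C)C(=O)C[C@@H]1[C@@H](/C=C(\C)[C@@H](OC(=O)[C@H](C)CC)CC=C)OC(=O)[C@@H]1C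
F2 | step 14 | macrocyclic Z-enone (C9 ketone of 29) | CC[C@@H](C)C(=O)O[C@H]1C/C=C(/C)C(=O)C[C@@H]2[C@@H](/C=C/1C)OC(=O)[C@@H]2C
F3 | step 10 | 6-acetoxy-3-ol from 1,4-opening of 19 | C=C(C)[C@@H](O[Si](C)(C)C(C)(C)C)C[C@@H](C(Br)=C)[C@H](OC(C)=O)/C=C(\C)[C@@H](O)CC=C
F4 | step 10 | 3,6-diol | C=C(C)[C@@H](O[Si](C)(C)C(C)(C)C)C[C@@H](C(Br)=C)[C@H](O)/C=C(\C)[C@@H](O)CC=C
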